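**Plan** (1H-indene numbering: C-1 ketone, C-2 and C-4 methyl esters, C-3 and C-5 hexadecyl, C-7 acid, ring fusion C-3a/C-7a)
1. The retrosynthesis first removes the C-7 carboxyl carbon (carbonylation of an enol triflate; the C7=C7a alkene made this way is hydrogenated last), which uncovers the enolised 1,7-dione 11.
2. In 11, C-7a is the central carbon of a 1,3-diketone, C-3a is the β-carbon of an acyl-alkylidene β-keto ester, and the six-membered ring is a 3-alkylcyclohex-2-enone. C3a–C7a (conjugate addition), C5=C6 (aldol condensation) and C2=C3 (Knoevenagel condensation) are therefore cut together, giving triketide ester 8 and ene-dione ester 6.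
3. 6 is cut to furan 5, and 5 to β-keto ester 3 and 1-octadecyne.
4. Forward: 6 and 8 are joined through C3a–C7a, then the five-membered and the six-membered ring close in the same pot; triflation, hydroxycarbonylation and hydrogenation complete the acid.
5. Stereochemistry: C-3a from the chiral squaramide in the conjugate addition, C-4 by equilibration to the pseudoaxial ester, C-7 and C-7a by syn addition of H2 on the face of H-3a.

Key step: step 5

Assumption: the quinine-derived squaramide (step 5) is taken to have the matched sense; if a first run shows the opposite, the quinidine-derived catalyst takes its place. The BINAP enantiomer (step 8) is chosen by trial.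

Step 1
Reactants: 1 heptadecanoyl chloride; 2 potassium methyl malonate
Product: 3 methyl 3-oxononadecanoate
Conditions: MgCl2, Et3N, MeCN, 0 °C to rt; then 1 M HCl
Reagents that add atoms: none
Why: C-acylation of the chelated magnesium enolate of the malonate half-ester followed by decarboxylation on acidic work-up (acylation/decarboxylation route to β-keto esters) should give the β-keto ester without O-acylation.

Step 2
Reactants: 3 methyl 3-oxononadecanoate; 4 1-octadecyne
Product: 5 methyl 2,5-dihexadecylfuran-3-carboxylate
Conditions: Ag2CO3 (2 equiv), KOAc, DMF, 80 °C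
Reagents that add atoms: none
Why: the silver-mediated oxidative C–H/C–H annulation of a 1,3-dicarbonyl compound with a terminal alkyne (C–C bond from the silver acetylide to the enolate carbon, then O-cyclisation) is a known furan synthesis and should give the 2,5-dialkylfuran-3-carboxylate.

Step 3
Reactants: 5 methyl 2,5-dihexadecylfuran-3-carboxylate
Product: 6 methyl (2E)-2-heptadecanoyl-4-oxoicos-2-enoate (the two ketone groups cis on the alkene)
Conditions: dimethyldioxirane, acetone, −20 °C to 0 °C
Reagents that add atoms: dimethyldioxirane CC1(C)OO1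
Why: epoxidation of the more electron-rich C4=C5 bond of the furan and opening of the epoxide (oxidative furan ring opening) should give the cis-ene-dione under neutral conditions.

Step 4
Reactants: 7 dehydroacetic acid
Product: 8 methyl 3,5-dioxohexanoate
Conditions: Mg(OMe)2, MeOH, reflux; then 2 M HCl
Reagents that add atoms: magnesium methoxide C[O-].C[O-].[Mg+2] in methanol CO
Why: methanolysis of the lactone and retro-Claisen loss of the 3-acetyl group as methyl acetate, with the product held as its magnesium chelate, should give the triketide ester.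

Step 5
Reactants: 6 methyl (2E)-2-heptadecanoyl-4-oxoicos-2-enoate; 8 methyl 3,5-dioxohexanoate
Product: 11 dimethyl (3aR,4R)-3,5-dihexadecyl-7-hydroxy-1-oxo-3a,4-dihydro-1H-indene-2,4-dicarboxylate, via Michael adduct 9 (not isolated), via cyclopentenone 10 (not isolated)
Conditions: quinine-derived 3,5-bis(trifluoromethyl)phenyl squaramide (5 mol %), toluene, −20 °C; then piperidine (20 mol %), 4 Å MS, 40 °C; then 1 M HCl
Reagents that add atoms: none
Why: The squaramide-bound enolate of the diketone methylene C-4 of 8 adds to the β-carbon of the acyl-alkylidene β-keto ester 6 (Michael addition, C3a–C7a), after which piperidine mediates a Knoevenagel condensation of the β-keto ester methylene with the hexadecyl ketone (C2=C3) and then an aldol condensation of the acetyl methyl group with the heptadecanoyl ketone (C5=C6). The closest known reaction type is the Robinson-type Michael/aldol annulation in the variant in which the methyl ketone of the donor attacks the ketone of the acceptor, joined to the base-mediated cyclopentenone formation from a 1,4-diketone. The five-membered ring closes 5-(enolexo)-exo-trig and the six-membered ring 6-(enolexo)-exo-trig, each followed by E1cB loss of water. C-3a is set by the catalyst, which holds the acceptor by two hydrogen bonds and shields one of its faces; C-7a carries no configuration in enol 11, and C-4 should equilibrate to the epimer with a pseudoaxial ester cis to C-3, which avoids allylic strain with the C-5 chain and the peri contact with the C-3 chain. The step needs the donor to react at its diketone methylene and not at C-2, the β-keto ester methylene to condense with the isolated ketone and not with the enolised heptadecanoyl ketone, and the acetyl methyl group rather than the heptadecanoyl methylene to close the six-membered ring; the acidity order within 8, the low electrophilicity of the enolised β-keto ester ketone and the lower hindrance of the methyl nucleophile should secure these.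

Step 6
Reactants: 11 dimethyl (3aR,4R)-3,5-dihexadecyl-7-hydroxy-1-oxo-3a,4-dihydro-1H-indene-2,4-dicarboxylate
Product: 12 dimethyl (3aR,4R)-3,5-dihexadecyl-1-oxo-7-(trifluoromethanesulfonyloxy)-3a,4-dihydro-1H-indene-2,4-dicarboxylate
Conditions: Tf2O, i-Pr2NEt, CH2Cl2, −78 °C
Reagents that add atoms: trifluoromethanesulfonic anhydride O=S(=O)(OS(=O)(=O)C(F)(F)F)C(F)(F)F
Why: O-sulfonylation of the enolised 1,3-diketone (enol triflate formation) should take place at the unhindered C-7 oxygen, which keeps the double bond endocyclic to the six-membered ring and exocyclic to the five-membered ring, whereas the C-1 oxygen is flanked by the C-2 ester.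

Step 7
Reactants: 12 dimethyl (3aR,4R)-3,5-dihexadecyl-1-oxo-7-(trifluoromethanesulfonyloxy)-3a,4-dihydro-1H-indene-2,4-dicarboxylate
Product: 13 (3aR,4R)-3,5-dihexadecyl-2,4-bis(methoxycarbonyl)-1-oxo-3a,4-dihydro-1H-indene-7-carboxylic acid
Conditions: Pd(OAc)2 (5 mol %), Ph2P(CH2)3PPh2, CO (1 atm), KOAc, DMF, rt; then H2O, dilute HCl
Reagents that add atoms: carbon monoxide [C-]#[O+]; potassium acetate CC(=O)[O-].[K+]
Why: oxidative addition of zerovalent palladium into the vinylogous acyl triflate, CO insertion and capture of the acylpalladium by acetate to a mixed anhydride that is hydrolysed on work-up (palladium-catalysed hydroxycarbonylation of a vinyl triflate) should install the free acid at C-7 beside the two methyl esters.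

Step 8
Reactants: 13 (3aR,4R)-3,5-dihexadecyl-2,4-bis(methoxycarbonyl)-1-oxo-3a,4-dihydro-1H-indene-7-carboxylic acid
Product: 14 (3aR,4R,7R,7aS)-3,5-dihexadecyl-2,4-bis(methoxycarbonyl)-1-oxo-3a,4,7,7a-tetrahydro-1H-indene-7-carboxylic acid
Conditions: H2 (60 atm), Ru(OAc)2(BINAP) (2 mol %, the matched enantiomer), MeOH, 30 °C
Reagents that add atoms: none
Why: carboxylate-directed homogeneous hydrogenation of an α,β-unsaturated acid should add both hydrogens syn to C-7 and C-7a on the face of H-3a, opposite the pseudoaxial C-4 ester, so that the ring fusion becomes cis and the acid ends cis to the C-4 ester and the five-membered ring, while the C5=C6 and C2=C3 alkenes, which the carboxylate does not direct, should remain.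

**Compound list**
1 | heptadecanoyl chloride | CCCCCCCCCCCCCCCCC(=O)Cl | starting material
2 | potassium methyl malonate (potassium 3-methoxy-3-oxopropanoate) | COC(=O)CC(=O)[O-].[K+] | starting material
3 | methyl 3-oxononadecanoate | CCCCCCCCCCCCCCCCC(=O)CC(=O)OC | intermediate
4 | 1-octadecyne | CCCCCCCCCCCCCCCCC#C | starting material
5 | methyl 2,5-dihexadecylfuran-3-carboxylate | CCCCCCCCCCCCCCCCc1cc(C(=O)OC)c(CCCCCCCCCCCCCCCC)o1 | intermediate
6 | methyl (2E)-2-heptadecanoyl-4-oxoicos-2-enoate (ketone groups cis) | CCCCCCCCCCCCCCCCC(=O)/C=C(/C(=O)OC)C(=O)CCCCCCCCCCCCCCCC | intermediate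
7 | dehydroacetic acid (3-acetyl-4-hydroxy-6-methyl-2H-pyran-2-one) | CC(=O)C1=C(O)C=C(C)OC1=O | starting material
8 | methyl 3,5-dioxohexanoate | CC(=O)CC(=O)CC(=O)OC | intermediate
9 | methyl (5R)-4-acetyl-5-heptadecanoyl-6-(methoxycarbonyl)-3,7-dioxotricosanoate (Michael adduct; C-4 and C-6 epimerisable) | CCCCCCCCCCCCCCCCC(=O)[C@H](C(C(C)=O)C(=O)CC(=O)OC)C(C(=O)OC)C(=O)CCCCCCCCCCCCCCCC | intermediate (not isolated)
10 | methyl (3R)-4-acetyl-2-hexadecyl-3-(1-methoxy-1,3-dioxononadecan-2-yl)-5-oxocyclopent-1-ene-1-carboxylate (C-4 and the side-chain centre epimerisable) | CC(=O)C1C(=O)C(C(=O)OC)=C(CCCCCCCCCCCCCCCC)[C@H]1C(C(=O)OC)C(=O)CCCCCCCCCCCCCCCC | intermediate (not isolated)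
11 | dimethyl (3aR,4R)-3,5-dihexadecyl-7-hydroxy-1-oxo-3a,4-dihydro-1H-indene-2,4-dicarboxylate (enol form of the 1,7-dione; H-3a and H-4 cis) | CCCCCCCCCCCCCCCCC1=CC(O)=C2C(=O)C(C(=O)OC)=C(CCCCCCCCCCCCCCCC)[C@H]2[C@H]1C(=O)OC | intermediate
12 | dimethyl (3aR,4R)-3,5-dihexadecyl-1-oxo-7-(trifluoromethanesulfonyloxy)-3a,4-dihydro-1H-indene-2,4-dicarboxylate | CCCCCCCCCCCCCCCCC1=CC(OS(=O)(=O)C(F)(F)F)=C2C(=O)C(C(=O)OC)=C(CCCCCCCCCCCCCCCC)[C@H]2[C@H]1C(=O)OC | intermediate
13 | (3aR,4R)-3,5-dihexadecyl-2,4-bis(methoxycarbonyl)-1-oxo-3a,4-dihydro-1H-indene-7-carboxylic acid | CCCCCCCCCCCCCCCCC1=CC(C(=O)O)=C2C(=O)C(C(=O)OC)=C(CCCCCCCCCCCCCCCC)[C@H]2[C@H]1C(=O)OC | intermediate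
14 | (3aR,4R,7R,7aS)-3,5-dihexadecyl-2,4-bis(methoxycarbonyl)-1-oxo-3a,4,7,7a-tetrahydro-1H-indene-7-carboxylic acid (all four ring hydrogens at C-3a, C-4, C-7, C-7a on one face) | CCCCCCCCCCCCCCCCC1=C[C@@H](C(=O)O)[C@H]2C(=O)C(C(=O)OC)=C(CCCCCCCCCCCCCCCC)[C@H]2[C@H]1C(=O)OC | target

**Step count and risks**
Total steps: 8. Longest linear sequence: 7 steps (steps 1, 2, 3, 5, 6, 7, 8).

Steps most likely to fail:

1. Step 5. Enantiomeric purity may be lost if the conjugate addition reverses, or if the ketone next to C-3a enolises, before the rings close; the tetracarbonyl intermediate may also drift into furans by O-cyclisation. Fallback: setting out from 6 and 8, the domino is run with piperidine alone to give the racemic diketone enol F1. F1 is taken through the conditions of steps 6 and 7 to the racemic triflate F2 and the racemic acid F3. F3 is resolved by crystallisation of its 1-phenylethylammonium salt F4 (from whichever enantiomer of the amine gives the less soluble salt with the 3aR,4R acid), and acidification with dilute HCl returns the route at 13.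

2. Step 8. The tetrasubstituted alkene may react slowly or on the wrong face, and ring-chain tautomerism of the acyl-acrylic acid to a hydroxybutenolide may remove the carboxylate direction. Fallback: setting out from 13, the ene-dicarbonyl unit C-1/C7a=C7/CO2H is reduced with Zn dust in AcOH at rt (electron-transfer conjugate reduction of a 4-oxo-2-enoic acid). C-7a should settle to the cis ring fusion and C-7 be protonated from the convex face, which returns the route at 14.

3. Step 7. Acetate or traces of water may attack the vinylogous acyl triflate and return 11, and base may shift protons in 13 towards its aromatic indanone isomer. Fallback: setting out from 12, reductive carboxylation with CO2 (1 atm), NiBr2 with 2,2'-bipyridine (10 mol %), Mn powder and Et4NI in DMA at rt (nickel-catalysed carboxylation of an alkenyl triflate) avoids both the external base and the oxygen nucleophile, and returns the route at 13.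

Further compounds
F1 | step 5 | dimethyl rac-(3aR,4R)-3,5-dihexadecyl-7-hydroxy-1-oxo-3a,4-dihydro-1H-indene-2,4-dicarboxylate | CCCCCCCCCCCCCCCCC1=CC(O)=C2C(=O)C(C(=O)OC)=C(CCCCCCCCCCCCCCCC)C2C1C(=O)OC
F2 | step 5 | dimethyl rac-(3aR,4R)-3,5-dihexadecyl-1-oxo-7-(trifluoromethanesulfonyloxy)-3a,4-dihydro-1H-indene-2,4-dicarboxylate | CCCCCCCCCCCCCCCCC1=CC(OS(=O)(=O)C(F)(F)F)=C2C(=O)C(C(=O)OC)=C(CCCCCCCCCCCCCCCC)C2C1C(=O)OC
F3 | step 5 | rac-(3aR,4R)-3,5-dihexadecyl-2,4-bis(methoxycarbonyl)-1-oxo-3a,4-dihydro-1H-indene-7-carboxylic acid | CCCCCCCCCCCCCCCCC1=CC(C(=O)O)=C2C(=O)C(C(=O)OC)=C(CCCCCCCCCCCCCCCC)C2C1C(=O)OC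
F4 | step 5 | 1-phenylethylammonium (3aR,4R)-3,5-dihexadecyl-2,4-bis(methoxycarbonyl)-1-oxo-3a,4-dihydro-1H-indene-7-carboxylate (the structure does not show the hand of the amine) | CCCCCCCCCCCCCCCCC1=CC(C(=O)[O-])=C2C(=O)C(C(=O)OC)=C(CCCCCCCCCCCCCCCC)[C@H]2[C@H]1C(=O)OC.CC([NH3+])c1ccccc1
F0 | step 8 | none | none
F0 | step 7 | none | none
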